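Begin at the far end of this flask, where the curve has to flatten. The 0.600 equiv of coupling partner are counted on the left-handed substrate, so c(coupling partner) starts at 0.300 mM against 1.00 mM of both substrates together. That makes coupling partner the limiting reagent, and since each product takes one coupling partner, conversion levels off near 30.0%.

in all of them: left-handed substrate 0.50 mM; right-handed substrate 0.50 mM; free catalyst 1 mol%
- Wednesday's: coupling partner 0.60 equiv; the very flask that is asked about, followed so far
- flask: coupling partner 0.600 equiv

Wednesday's run (percent of the left-handed substrate and right-handed substrate together charged)

| time / s | left-handed product / % | left-handed substrate / % |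
|---|---|---|
| 10.0 | 0 | 49.5 |
| 15.0 | 0.8 | 48.9 |
| 25.0 | 1.5 | 48.7 |
| 50.0 | 2.1 | 47.5 |
| 90.0 | 3.3 | 45.7 |

(scatter of a reading: 0.3 percentage points)

- free catalyst is single-handed; left-handed substrate and right-handed substrate are mirror images of each other, charged as a racemate, each of them at the stated concentration
- reactions considered so far: free catalyst + left-handed substrate <-> catalyst intermediate A; free catalyst + right-handed substrate <-> catalyst intermediate B; coupling partner + catalyst intermediate A -> free catalyst + left-handed product; coupling partner + catalyst intermediate B -> free catalyst + right-handed product; left-handed substrate <-> right-handed substrate; coupling partner + free catalyst -> spent catalyst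
- no earlier run changes the charge of free catalyst; that part of a forecast is a guess
- no earlier run changes the charge of coupling partner; that part of a forecast is a guess

1. apparent order in coupling partner when 20% of the left-handed substrate and right-handed substrate together are converted (percent change of the rate of making left-handed product for one percent more coupling partner charged)
2. apparent order in free catalyst when 20% of the left-handed substrate and right-handed substrate together are converted (percent change of the rate of making left-handed product for one percent more free catalyst charged)

Now walk back up the curve. In Wednesday's run, left-handed product climbs 2.5 percentage points between 15.0 s and 90.0 s, but right-handed substrate and right-handed product go unread, so you have no clock for total conversion. You need none. At 20% conversion, 0.200 mM of coupling partner has been used, which leaves c(coupling partner) at 0.100 mM, a third of the charge, and the curve then bends towards its level.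

Charge a little more coupling partner, keep both substrates as they are, and compare at the same conversion: the same amount is subtracted, so the extra stands in what is left and counts for more there. Call the charge over what is left at that moment the leverage, here 3.00. Each coupling step is first order in coupling partner, so my own reckoning puts the order in coupling partner at the leverage; the order in free catalyst I simply take as one, which is a guess.

The forecast gives 1.4 in coupling partner and 0.95 in free catalyst. On coupling partner it parts from my reckoning over the charge, “assuming equivalents refer to total substrate”.

The flask gives 3.0 in coupling partner, against a leverage of 3.00, and 1.2 in free catalyst.

    free catalyst + left-handed substrate ⇌ catalyst intermediate A (K = 980 L mol⁻¹, k = 9.70 × 10⁵ L mol⁻¹ s⁻¹)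
    free catalyst + right-handed substrate ⇌ catalyst intermediate B (K = 30000 L mol⁻¹, k = 2.30 × 10⁵ L mol⁻¹ s⁻¹)
    coupling partner + catalyst intermediate A → free catalyst + left-handed product (k = 12000 L mol⁻¹ s⁻¹)
    coupling partner + catalyst intermediate B → free catalyst + right-handed product (k = 2400 L mol⁻¹ s⁻¹)
    left-handed substrate ⇌ right-handed substrate (k = 0.00180 s⁻¹)
    coupling partner + free catalyst → spent catalyst (k = 54.0 L mol⁻¹ s⁻¹)

The point of 20% conversion comes at 1.43 min, with left-handed product forming at 0.0137 mM min⁻¹. By 4.00 min coupling partner stands at 5.69% of its own charge, so the leverage, charge over what is left, has reached 17.6.

The runs come from a simulation on assumed constants, and the scatter is random.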